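**Plan**

1. Numbering (eudesmane): ring A = C1–C2–C3–C4–C5–C10, ring B = C5–C6–C7–C8–C9–C10, C14 = methyl on C10, C15 on C4, C11(–C12, =C13) on C7; β = the face of C14.
2. Retrosynthesis: the C5–OOH / C4=C15 pair goes back to a C4(CH3)=C5 alkene (singlet-oxygen ene reaction); then C11=C13 (methylenation), the C12 ester (oxidation) and C7–C11 (enolate allylation) are cut; the two esters go back to C3 and C8 carbonyl groups.
3. The remaining bicyclic enone is cut at C1–C10 and C4–C5 at once: ring A is the Robinson annulation product of ethyl vinyl ketone (C1, C2, C3, C4, C15) on a ring B 2-methylcyclohexanone whose C8 carbonyl is masked as a dioxolane.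
4. Enabling feature: quaternary, methyl-bearing C10 lies next to oxygenated C5, and the C3 oxygen is 1,5 to C5 through C10–C1–C2 and 1,3 through C4 inside ring A, with the one-carbon branch C15 on C4, so a Michael retron and an aldol retron share one ethyl ketone.
5. Forward: ring B is bought, ring A is annulated onto it in step 2, then C3, C7 and C8 are elaborated and the hydroperoxide is installed last.
6. Stereochemistry: C10 from the (R)-1-phenylethylamine auxiliary in the annulation; C3, C8 and C5 by attack steered by the axial C10 methyl group (hydride twice, singlet oxygen once); C7 by thermodynamic equilibration.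

Key step: step 2

Remark: ketone 1 is taken as the commercial racemate; its stereocenter is erased in the enamine of step 2, so no resolution is needed.

**Route**

Step 1
Reactants: 1 rac-7-methyl-1,4-dioxaspiro[4.5]decan-8-one; 2 (R)-1-phenylethylamine
Product: 3 (R)-N-(7-methyl-1,4-dioxaspiro[4.5]decan-8-ylidene)-1-phenylethanamine (ketimine; both epimers at the methyl-bearing carbon)
Conditions: TsOH·H2O (cat.), toluene, reflux, Dean–Stark
Reagents that add atoms: none
Why: Acid-catalysed ketimine condensation driven by azeotropic removal of water; the configuration at the methyl-bearing carbon is immaterial because both epimers converge on one enamine tautomer in step 2.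

Step 2
Reactants: 3 ketimine; 4 ethyl vinyl ketone (pent-1-en-3-one)
Product: 9 8,8-(ethylenedioxy)-11,12,13-trinoreudesm-4-en-3-one [(4aR)-6,6-(ethylenedioxy)-1,4a-dimethyl-4,4a,5,6,7,8-hexahydronaphthalen-2(3H)-one; 10β-methyl], via enamine tautomer 5 (not isolated), via Michael adduct imine 6 (not isolated), via diketone 7 (not isolated), via ketol 8 (not isolated)
Conditions: 4 (1.5 equiv), THF, 40 °C; then 20% aq. AcOH, rt; then NaOMe (0.2 equiv), MeOH, 60 °C (telescoped, no isolation)
Reagents that add atoms: none
Why: Imine 3 equilibrates with its tetrasubstituted secondary enamine 5, which adds to 4 through a compact, chair-like aza-ene transition state in which the N–H is passed to the α-carbon of the enone, so that C1–C10 and the quaternary C10 are formed in 6; acid hydrolysis then frees 1,5-diketone 7 and the auxiliary, and methoxide forms the C4 enolate of the ethyl ketone, which adds to the C5 carbonyl (ketol 8) and dehydrates by E1cB to the tetrasubstituted enone, forming C4–C5. The closest known reaction type is the asymmetric Robinson annulation of 2-methylcyclohexanones through chiral 1-phenylethylamine imines (deracemizing Michael addition followed by aldol condensation), which is standard for 10-methyloctalones and cyperone-type enones. Ring A (C1–C2–C3–C4–C5–C10) is the only ring closed, in a 6-(enolendo)-exo-trig aldol addition onto the ring B carbonyl. C10 is the only stereocenter that survives the step and is set by the auxiliary: with the benzylic C–H lying in the enamine plane toward C6, the phenyl group shields one face and the enone should add to the other, which with the (R)-amine corresponds to the 10β-methyl (10R) series. The step needs C- over N-alkylation at the methyl-bearing α-carbon, secured by the preference for the more substituted enamine and by the internal proton transfer, and survival of the dioxolane, secured by the mild acid and the basic final stage. Competing aldol modes (C2 onto C5, C6 onto C3) are reversible and cannot end in a conjugated enone, so the fused enone should be the sink.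

Step 3
Reactants: 9 enone ketal
Product: 10 8,8-(ethylenedioxy)-11,12,13-trinoreudesm-4-en-3β-ol (3S,10R)
Conditions: NaBH4, CeCl3·7H2O, MeOH, −20 °C
Reagents that add atoms: none
Why: Luche 1,2-reduction of the enone, in which hydride should add axially to C3 from the α face of the half-chair ring A to give the equatorial 3β-alcohol, as is general for 10-methyl 4-en-3-ones, while the dioxolane is untouched.

Step 4
Reactants: 10 allylic alcohol
Product: 11 8,8-(ethylenedioxy)-3β-(isobutyryloxy)-11,12,13-trinoreudesm-4-ene
Conditions: (i-PrCO)2O, Et3N, DMAP (cat.), CH2Cl2, 0 °C to rt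
Reagents that add atoms: isobutyric anhydride, CC(C)C(=O)OC(=O)C(C)C
Why: DMAP-catalysed acylation of the equatorial secondary alcohol, which installs the isobutyrate of the target with retention at C3 and at the same time protects the acid-sensitive allylic alcohol for the next steps.

Step 5
Reactants: 11 isobutyrate ketal
Product: 12 3β-(isobutyryloxy)-11,12,13-trinoreudesm-4-en-8-one
Conditions: PPTS (cat.), acetone/H2O, 50 °C
Reagents that add atoms: water, O
Why: Acid-catalysed acetal hydrolysis under pyridinium catalysis, mild enough that the allylic ester should not ionize, frees the C8 ketone.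

Step 6
Reactants: 12 ketone; 13 allyl bromide
Product: 15 7β-allyl-3β-(isobutyryloxy)-11,12,13-trinoreudesm-4-en-8-one, via lithium enolate 14 (not isolated)
Conditions: LiN(SiMe3)2 (1.05 equiv), THF, −78 °C; 13, DMPU, −78 to −30 °C; then DBU (cat.), toluene, 60 °C
Reagents that add atoms: none
Why: Kinetic enolate alkylation, in which the amide base should deprotonate the ketone (far more acidic than the hindered isobutyrate) at C7, the α-methylene remote from quaternary C10, and enolate 14 is allylated by 13; the base equilibration afterwards places the allyl group in the equatorial 7β position.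

Step 7
Reactants: 15 allyl ketone
Product: 16 7β-allyl-3β-(isobutyryloxy)-11,12,13-trinoreudesm-4-en-8β-ol
Conditions: LiBH(s-Bu)3 (1.1 equiv), THF, −78 °C; then H2O
Reagents that add atoms: none
Why: Bulky-hydride reduction of a 2-alkylcyclohexanone, in which the reagent should approach C8 along the equatorial trajectory from the α face (the axial β trajectory is blocked by the syn-axial C10 methyl group) and give the axial 8β-alcohol cis to the 7β substituent; the ester is inert at this temperature.

Step 8
Reactants: 16 axial alcohol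
Product: 17 8β-acetoxy-7β-allyl-3β-(isobutyryloxy)-11,12,13-trinoreudesm-4-ene
Conditions: Ac2O, Et3N, DMAP (cat.), CH2Cl2, rt to 40 °C
Reagents that add atoms: acetic anhydride, CC(=O)OC(C)=O
Why: DMAP-catalysed acetylation of the hindered axial alcohol with retention at C8.

Step 9
Reactants: 17 allyl diester
Product: 19 8β-acetoxy-3β-(isobutyryloxy)-13-noreudesm-4-en-12-al, via diol 18 (not isolated)
Conditions: OsO4 (2 mol %), NaIO4, 2,6-lutidine, dioxane/H2O, rt
Reagents that add atoms: osmium tetroxide (oxygen carrier), O=[Os](=O)(=O)=O; sodium periodate (terminal oxidant), [Na+].[O-]I(=O)(=O)=O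
Why: Lemieux–Johnson oxidation, in which OsO4 should dihydroxylate only the unhindered monosubstituted alkene (the tetrasubstituted C4=C5 bond, flanked by quaternary C10 and the allylic ester, reacts far more slowly) and NaIO4 cleaves diol 18 to the aldehyde.

Step 10
Reactants: 19 aldehyde
Product: 20 8β-acetoxy-3β-(isobutyryloxy)eudesma-4,11(13)-dien-12-al
Conditions: 37% aq. CH2O, pyrrolidine (10 mol %), EtCO2H (10 mol %), i-PrOH, 45 °C
Reagents that add atoms: formaldehyde, C=O
Why: Amine-catalysed Mannich condensation with formaldehyde (α-methylenation of an aldehyde), chemoselective for the aldehyde α-carbon C11 over the three ester groups, creates C11=C13 without touching C7.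

Step 11
Reactants: 20 enal
Product: 22 methyl 8β-acetoxy-3β-(isobutyryloxy)eudesma-4,11(13)-dien-12-oate, via acrylic acid 21 (not isolated)
Conditions: NaClO2, NaH2PO4, 2-methylbut-2-ene, t-BuOH/H2O, 0 °C to rt; then MeI, K2CO3, DMF, rt
Reagents that add atoms: sodium chlorite, [Na+].[O-]Cl=O; iodomethane, CI
Why: Pinnick oxidation of the enal to acrylic acid 21 (hypochlorous acid is scavenged by 2-methylbut-2-ene, so both alkenes should survive) followed by O-alkylation of the carboxylate with MeI; no stereocenter is involved.

Step 12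
Reactants: 22 ene precursor
Product: 23 methyl 8β-acetoxy-5α-hydroperoxy-3β-(isobutyryloxy)eudesma-4(15),11(13)-dien-12-oate (3S,5S,7R,8R,10R)
Conditions: O2, visible light, tetraphenylporphyrin (cat.), CH2Cl2, 0 °C
Reagents that add atoms: dioxygen, O=O
Why: Schenck ene reaction, in which singlet oxygen should attack the tetrasubstituted C4=C5 bond from the α face, anti to the axial C10 methyl group, bond to C5 and take a hydrogen from the C4 methyl group (methyl hydrogens are preferred over ring hydrogens in 1,2-dialkylcyclohexenes and the C3 hydrogen geminal to the acyloxy group is deactivated), which sets the 5α-hydroperoxide and the C4=C15 methylene group while the electron-poor acrylate stays inert.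

**Compound list**

1 | rac-7-methyl-1,4-dioxaspiro[4.5]decan-8-one | CC1CC2(OCCO2)CCC1=O | starting material
2 | (R)-1-phenylethylamine | C[C@@H](N)c1ccccc1 | starting material
3 | (R)-N-(7-methyl-1,4-dioxaspiro[4.5]decan-8-ylidene)-1-phenylethanamine | CC1CC2(OCCO2)CCC1=N[C@H](C)c1ccccc1 | intermediate
4 | ethyl vinyl ketone (pent-1-en-3-one) | C=CC(=O)CC | starting material
5 | enamine tautomer, (R)-N-(7-methyl-1,4-dioxaspiro[4.5]dec-7-en-8-yl)-1-phenylethanamine | CC1=C(N[C@H](C)c2ccccc2)CCC2(OCCO2)C1 | intermediate (not isolated)
6 | Michael adduct imine, 1-[(7R)-7-methyl-8-{[(R)-1-phenylethyl]imino}-1,4-dioxaspiro[4.5]decan-7-yl]pentan-3-one | CCC(=O)CC[C@]1(C)CC2(OCCO2)CCC1=N[C@H](C)c1ccccc1 | intermediate (not isolated)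
7 | diketone, (R)-7-methyl-7-(3-oxopentyl)-1,4-dioxaspiro[4.5]decan-8-one | CCC(=O)CC[C@]1(C)CC2(OCCO2)CCC1=O | intermediate (not isolated)
8 | ketol, 8,8-(ethylenedioxy)-5-hydroxy-11,12,13-trinoreudesman-3-one (10R; C4 and C5 not defined) | CC1C(=O)CC[C@]2(C)CC3(OCCO3)CCC12O | intermediate (not isolated)
9 | 8,8-(ethylenedioxy)-11,12,13-trinoreudesm-4-en-3-one (10R) | O=C1CC[C@]2(C)CC3(OCCO3)CCC2=C1C | intermediate
10 | 8,8-(ethylenedioxy)-11,12,13-trinoreudesm-4-en-3β-ol (3S,10R) | C1CC2=C(C)[C@@H](O)CC[C@]2(C)CC13OCCO3 | intermediate
11 | 8,8-(ethylenedioxy)-3β-(isobutyryloxy)-11,12,13-trinoreudesm-4-ene | C1CC2=C(C)[C@@H](OC(=O)C(C)C)CC[C@]2(C)CC13OCCO3 | intermediate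
12 | 3β-(isobutyryloxy)-11,12,13-trinoreudesm-4-en-8-one | C1CC2=C(C)[C@@H](OC(=O)C(C)C)CC[C@]2(C)CC1=O | intermediate
13 | allyl bromide | C=CCBr | starting material
14 | lithium enolate of 12 (C7=C8–OLi) | [Li]OC1=CCC2=C(C)[C@@H](OC(=O)C(C)C)CC[C@]2(C)C1 | intermediate (not isolated)
15 | 7β-allyl-3β-(isobutyryloxy)-11,12,13-trinoreudesm-4-en-8-one | C=CC[C@H]1CC2=C(C)[C@@H](OC(=O)C(C)C)CC[C@]2(C)CC1=O | intermediate
16 | 7β-allyl-3β-(isobutyryloxy)-11,12,13-trinoreudesm-4-en-8β-ol | C=CC[C@H]1CC2=C(C)[C@@H](OC(=O)C(C)C)CC[C@]2(C)C[C@H]1O | intermediate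
17 | 8β-acetoxy-7β-allyl-3β-(isobutyryloxy)-11,12,13-trinoreudesm-4-ene | C=CC[C@H]1CC2=C(C)[C@@H](OC(=O)C(C)C)CC[C@]2(C)C[C@H]1OC(C)=O | intermediate
18 | diol, 8β-acetoxy-7β-(2,3-dihydroxypropyl)-3β-(isobutyryloxy)-11,12,13-trinoreudesm-4-ene (both carbinol epimers) | OCC(O)C[C@H]1CC2=C(C)[C@@H](OC(=O)C(C)C)CC[C@]2(C)C[C@H]1OC(C)=O | intermediate (not isolated)
19 | 8β-acetoxy-3β-(isobutyryloxy)-13-noreudesm-4-en-12-al | O=CC[C@H]1CC2=C(C)[C@@H](OC(=O)C(C)C)CC[C@]2(C)C[C@H]1OC(C)=O | intermediate
20 | 8β-acetoxy-3β-(isobutyryloxy)eudesma-4,11(13)-dien-12-al | C=C(C=O)[C@H]1CC2=C(C)[C@@H](OC(=O)C(C)C)CC[C@]2(C)C[C@H]1OC(C)=O | intermediate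
21 | 8β-acetoxy-3β-(isobutyryloxy)eudesma-4,11(13)-dien-12-oic acid | C=C(C(=O)O)[C@H]1CC2=C(C)[C@@H](OC(=O)C(C)C)CC[C@]2(C)C[C@H]1OC(C)=O | intermediate (not isolated)
22 | methyl 8β-acetoxy-3β-(isobutyryloxy)eudesma-4,11(13)-dien-12-oate | C=C(C(=O)OC)[C@H]1CC2=C(C)[C@@H](OC(=O)C(C)C)CC[C@]2(C)C[C@H]1OC(C)=O | intermediate
23 | methyl 8β-acetoxy-5α-hydroperoxy-3β-(isobutyryloxy)eudesma-4(15),11(13)-dien-12-oate (3S,5S,7R,8R,10R) | C=C(C(=O)OC)[C@H]1C[C@@]2(OO)C(=C)[C@@H](OC(=O)C(C)C)CC[C@]2(C)C[C@H]1OC(C)=O | target

**Step count and risks**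

Total step count: 12. Longest linear sequence: 12 steps (1 to 23).

Steps most likely to fail:

Step 12. Hydrogen abstraction from C6 (oxygen then bonds to C4) or from C3 may compete with abstraction from C15, attack on the β face may not be fully suppressed, and the tertiary allylic hydroperoxide may fragment on handling. Fallback: from 22, epoxidation with mCPBA from the α face should give the 4α,5α-epoxide F1. Isomerization with Me3SiOTf/DBU, with loss of a C15 proton, should give the 5α-trimethylsilyl ether F2, and mild aqueous acid should give the tertiary allylic alcohol F3. Acid-catalysed perhydrolysis (50% H2O2, cat. H2SO4, Et2O, 0 °C), with capture of the allyl cation at its tertiary end anti to the C10 methyl group, would come back to the route at 23.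

Step 6. Proton exchange between enolate and product may cause double allylation, some deprotonation may occur toward C9, and the base may attack the isobutyrate. Fallback: from 12, condensation with pyrrolidine (cat. TsOH, benzene, Dean–Stark) should give the less substituted pyrrolidine enamine F4. Stork enamine alkylation with 13 in MeCN and hydrolysis (aq. AcOH/NaOAc), followed by the same base equilibration, would come back to the route at 15.

Step 2. Facial discrimination in the conjugate addition may be incomplete, which lowers the enantiomeric purity of everything downstream, and the addition to the hindered ketimine may be slow enough for N-alkylation or polymerization of 4 to compete. Fallback: from 1 and 4, a base-mediated Robinson annulation (KOH, MeOH, reflux) would give the racemic enone ketal F5 and Luche reduction the racemic 3,10-cis allylic alcohol F6. A lipase-catalysed kinetic resolution (Candida antarctica lipase B, vinyl acetate, t-BuOMe) is expected, by the usual preference of lipases for the (R)-carbinol, to acetylate the (3R,10S)-enantiomer to the acetate F7 and to leave the (3S,10R)-alcohol, which is 10, where the route is rejoined.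

Further compounds
F1 | step 12 | methyl 8β-acetoxy-4α,5α-epoxy-3β-(isobutyryloxy)eudesm-11(13)-en-12-oate | C=C(C(=O)OC)[C@H]1C[C@@]2(O3)[C@@]3(C)[C@@H](OC(=O)C(C)C)CC[C@]2(C)C[C@H]1OC(C)=O
F2 | step 12 | methyl 8β-acetoxy-3β-(isobutyryloxy)-5α-(trimethylsilyloxy)eudesma-4(15),11(13)-dien-12-oate | C=C(C(=O)OC)[C@H]1C[C@@]2(O[Si](C)(C)C)C(=C)[C@@H](OC(=O)C(C)C)CC[C@]2(C)C[C@H]1OC(C)=O
F3 | step 12 | methyl 8β-acetoxy-5α-hydroxy-3β-(isobutyryloxy)eudesma-4(15),11(13)-dien-12-oate | C=C(C(=O)OC)[C@H]1C[C@@]2(O)C(=C)[C@@H](OC(=O)C(C)C)CC[C@]2(C)C[C@H]1OC(C)=O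
F4 | step 6 | 3β-(isobutyryloxy)-8-(pyrrolidin-1-yl)-11,12,13-trinoreudesma-4,7-diene | C1(N3CCCC3)=CCC2=C(C)[C@@H](OC(=O)C(C)C)CC[C@]2(C)C1
F5 | step 2 | racemic 8,8-(ethylenedioxy)-11,12,13-trinoreudesm-4-en-3-one (both enantiomers) | O=C1CC[C@]2(C)CC3(OCCO3)CCC2=C1C.O=C1CC[C@@]2(C)CC3(OCCO3)CCC2=C1C
F6 | step 2 | racemic 3,10-cis 8,8-(ethylenedioxy)-11,12,13-trinoreudesm-4-en-3-ol (both enantiomers) | C1CC2=C(C)[C@@H](O)CC[C@]2(C)CC13OCCO3.C1CC2=C(C)[C@H](O)CC[C@@]2(C)CC13OCCO3
F7 | step 2 | (3R,10S)-3-acetoxy-8,8-(ethylenedioxy)-11,12,13-trinoreudesm-4-ene | C1CC2=C(C)[C@H](OC(C)=O)CC[C@@]2(C)CC13OCCO3
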